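Remark on the chemistry: olivetolic acid and benzyl bromide are taken as purchasable. The ring B carboxyl is carried as a benzyl ester rather than a tert-butyl ester; this changes a protecting group only and leaves the skeletons of 6 and 7 and the bond made in the key step untouched. No error was found in the structures of the planned key step or of the three alternatives.

## Structural features

Compound 10 is a diaryl ether of two 6-pentyl-β-resorcylate rings that both derive from the olivetolic acid skeleton; it has no stereocentre, so no stereochemical relationship has to be set. Numbered from the carboxyl-bearing carbon, ring A carries the methyl ester (C1), the ether oxygen (C2), a free hydroxyl (C4) and pentyl (C6); ring B carries the free acid (C1), a hydroxyl (C2), a methoxy group (C4), the ether oxygen (C5) and pentyl (C6). The ether bond joins ring A C2, ortho to an ester, to ring B C5, which is wedged between the C4 methoxy group and the C6 pentyl chain; three ortho substituents on two electron-rich rings make this bond the real difficulty, because intermolecular copper-mediated or SNAr etherification is poor here. A second difficulty is differentiation: two carboxyl groups (one methyl ester, one free acid) and four phenolic oxygens in four different states (free on ring A C4, diaryl ether, methyl ether, ester-chelated hydroxyl on ring B C2). The fragile part is ring B, a salicylic acid with a para methoxy group that loses CO2 readily in acid or on heating, so the last steps should be neutral; the ring A methyl ester must survive them as well. The decisive feature is the ortho pairing on each ring: the ring A C1 carbonyl lies next to the C2 oxygen and the ring B C4 oxygen lies next to C5, so an ester bond from the ring A carbonyl to the ring B C4 oxygen would close a seven-membered lactone; 10 is therefore a depsidone (dibenzo[b,e][1,4]dioxepin-11-one) opened by methanol and O-methylated. The key step uses the fact that ring B C5 is para to the ring B C2 hydroxyl: in the matching para-depside the ring A C2 hydroxyl is held next to C5–H, and oxidation of the phenols can forge the O–C5 bond as a ring closure.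

## Logic of the disconnections

10 to 9. The two O–CH2Ph bonds (ether on ring A C4, ester on the ring B carboxyl) are put back. One neutral hydrogenolysis then frees phenol and acid together, with no acid near the decarboxylation-prone ring B; this is the reason for a benzyl rather than a tert-butyl ester. Everything polar but the chelated ring B C2 hydroxyl is masked in 9. The demand is that both benzyl groups survive all earlier steps and that the final reduction leaves the diaryl ether and the methyl ester alone.

9 to 7 (through 8). The O–CH3 bond on ring B C4 and the acyl C–OCH3 bond of the ring A ester are cut, and the acyl carbon is reconnected to the ring B C4 oxygen. The lactone of 7 distinguishes the two carboxyls and marks exactly the ring B oxygen that must be methylated. The gain is a compact tricycle with no regiochemical question left. The demand is that methoxide attacks only the lactone carbonyl, that methylation spares the chelated C2 hydroxyl, and that the liberated phenoxide does not cause aryl migration.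

7 to 6. The ether bond between the ring A C2 oxygen and ring B C5 is cut; this is the strategic cut. The hardest bond is thereby made as a ring closure inside an ester tether, on a C–H position that needs no prior functionalisation. 6 is a plain ester of two nearly identical halves. The demand on the forward step is threefold: reaction at C5 and not C3, ring closure instead of intermolecular coupling, and a stop before the more electron-rich product is oxidised further. The design of 6 answers this as follows:
- Both C2 hydroxyls are free, because one is oxidised and the other is the nucleophile.
- The ring A C4 oxygen is benzylated; being meta to the ring A phenolic oxygen it does not make ring A much easier to oxidise than ring B.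
- C3 of ring B is not blocked by halogen, because halogenation of 3 is expected to prefer C5, the very position that must stay free.

6 to 5 + 3. The ester bond between the ring A carbonyl and the ring B C4 oxygen is cut. It is the only ester that a non-chelated hydroxyl of 3 can form. The gain is two monocyclic pieces of the same carbon skeleton. The demand is acylation at the C4 hydroxyl of 3 only, with the ortho hydroxyl of 5 not interfering.

5 to 4 to 3. The ring A C4 O–CH2Ph bond is cut and the carboxyl is traced back to its benzyl ester. In this way 3 is both the ring B component and the precursor of ring A, so both halves converge on one intermediate. The demand is selective benzylation of the C4 hydroxyl and an ester hydrolysis that spares the benzyl ether and avoids decarboxylation.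

3 to 1 + 2. The carboxyl O–CH2Ph bond is cut, leading to two commercial compounds. The demand is alkylation of the carboxylate without touching either phenol.

## Other disconnections considered

Alternative 1: The cut removes two bonds at ring A, the ether bond from ring A C2 to the oxygen on ring B C5 and the bond from ring A C1 to its carboxyl carbon. In the forward direction CsF would release a 3-(triflyloxy)aryne from the silyl bis(triflate) A1. The caesium phenoxide of the 5-hydroxy ring B ester A2 would add at the aryne carbon remote from the triflate, and the aryl anion formed between the new ether and the triflate would be carboxylated by carbon dioxide A3 to give acid A4, whose triflate marks the later position of the pentyl chain.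
- In favour: an aryne is electrophilic enough to accept a phenoxide flanked by methoxy and pentyl, and the inductive pull of the triflate fixes the direction of addition.
- Better than the chosen plan on site selectivity: the oxygen already sits on ring B C5 in A2, so no C3/C5 question arises and nothing depends on the redox behaviour of two similar phenols.
- Against: A2 is a 2,4,5-trioxygenated benzoate that 1 does not provide without an extra ring oxidation, and A1 needs its own sequence.
- Against, mechanistically: an aryl anion next to a triflate can expel triflate (a second aryne) or suffer triflyl migration before A3 arrives, and the phenoxide is itself reversibly carbonated by A3.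
- Step economy: after A4 come esterification, an sp2–sp3 coupling of a doubly ortho-substituted triflate with a pentyl organometallic, and hydrogenolysis. The whole is clearly longer than the seven steps of the chosen plan, which draws both rings from 1.
- Equal: neither plan has a stereochemical burden.

Alternative 2: The cut removes the ring B bonds C1–C2 and C5–C6, so ring B is built onto an ether oxygen already attached to ring A. In the forward direction the vinylketene acetal A5 (a 4-aryloxy-1,3-dimethoxy-1-silyloxybutadiene, aryl = ring A) and benzyl oct-2-ynoate A6 would undergo a Diels–Alder reaction; loss of methanol and of the silyl group would aromatise the adduct to A7.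
- In favour: all substituents of ring B are placed in one step, and the nucleophilic diene terminus bearing the aryloxy group is matched with the β-carbon of the ynoate.
- Better than the chosen plan on differentiation: the C4 methoxy group and the free C2 hydroxyl are built in, so no selective methylation is needed.
- Better on the end game: A7 is the same compound as 9, so only the hydrogenolysis remains after the key step, against two operations in the chosen plan.
- Against: A6 is a singly activated, β-alkylated alkyne and a sluggish dienophile, and the reacting terminus of A5 carries the bulky aryloxy group, so the C5–C6 bond must form between two fully substituted carbons.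
- Against: A5 is hydrolytically fragile, and its preparation requires O-alkylation of a chelated, hindered ring A salicylate hydroxyl followed by enol silylation. A conjugate addition without ring closure is a likely competing path.
- Step economy: the count would be similar to the chosen plan or slightly higher, with only ring A taken from 1.
- Equal: no stereocentre in either plan.

Alternative 3: The cut removes the ring B bonds C1–C6 and C2–C3 and takes ring B back to a non-aromatic dione. In the forward direction dibenzyl malonate A9 would add to the 3-aryloxy enone A8 (Michael addition), and the methyl ketone enolate would close onto one ester (Dieckmann condensation) to give the racemic cyclohexanedione A10.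
- In favour: classical carbanion chemistry, cheap reagents, no metal catalyst and no electrolysis; on operational simplicity of the key step it is the better of the two.
- Equal: the three stereocentres of A10 are erased on aromatisation, so, as in the chosen plan, no stereocontrol is needed. The later methylation of the C4 oxygen next to a chelated C2 hydroxyl is the same problem as in the chosen plan.
- Against, and decisive: A10 must be dehydrogenated to the resorcinol, but a 1,3-dione with an aryloxy leaving group on the carbon next to a carbonyl can aromatise more easily by eliminating the ring A phenol. That would break the very ether bond the plan was meant to secure.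
- Against: conjugate addition to an α-oxygenated, β-alkylated enone is slow, and A8 again requires alkylation of the hindered ring A hydroxyl and an aldol condensation.
- Step economy: the plan is longer (fragment synthesis, key step, aromatisation, methylation, deprotection) than the seven steps of the chosen plan.

Key step: step 5

## Route

Step 1
Reactants: 1 olivetolic acid (2,4-dihydroxy-6-pentylbenzoic acid); 2 benzyl bromide
Product: 3 benzyl 2,4-dihydroxy-6-pentylbenzoate
Conditions: KHCO3 (1.2 equiv), DMF, rt
Reagents that add atoms: none
Why: Bicarbonate deprotonates only the carboxylic acid, and the carboxylate is O-alkylated by SN2; neither phenol is ionised, and the absence of heat and acid avoids decarboxylation of the β-resorcylic acid.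

Step 2
Reactants: 3 benzyl 2,4-dihydroxy-6-pentylbenzoate; 2 benzyl bromide
Product: 4 benzyl 4-(benzyloxy)-2-hydroxy-6-pentylbenzoate
Conditions: BnBr (1.05 equiv), K2CO3, acetone, reflux
Reagents that add atoms: none
Why: Williamson ether synthesis; the C2 hydroxyl is hydrogen-bonded to the ester carbonyl and is the poorer nucleophile, so the para C4 hydroxyl should be alkylated selectively with one equivalent of halide.

Step 3
Reactants: 4 benzyl 4-(benzyloxy)-2-hydroxy-6-pentylbenzoate
Product: 5 4-(benzyloxy)-2-hydroxy-6-pentylbenzoic acid
Conditions: KOH (5 equiv), DMSO–H2O (4:1), 80 °C; then 1 M HCl to pH 3 at 0 °C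
Reagents that add atoms: potassium hydroxide, [K+].[OH-] (its oxygen becomes a carboxyl oxygen)
Why: Saponification (acyl–oxygen cleavage) of the doubly ortho-substituted ester by poorly solvated hydroxide in aqueous DMSO; the benzyl aryl ether is inert to base, and the acid is released only in the cold because the carboxylate is stable whereas the free acid can decarboxylate when heated.

Step 4
Reactants: 5 4-(benzyloxy)-2-hydroxy-6-pentylbenzoic acid; 3 benzyl 2,4-dihydroxy-6-pentylbenzoate
Product: 6 benzyl 4-{[4-(benzyloxy)-2-hydroxy-6-pentylbenzoyl]oxy}-2-hydroxy-6-pentylbenzoate (the para-depside)
Conditions: DCC (1.2 equiv), DMAP (0.1 equiv), CH2Cl2, 0 °C to rt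
Reagents that add atoms: none
Why: Steglich esterification; the ortho hydroxyls of both partners are tied up in hydrogen bonds to their carbonyl groups, so the activated acid should be taken up by the free C4 hydroxyl of 3, the usual selectivity in para-depside assembly.

Step 5
Reactants: 6 benzyl 4-{[4-(benzyloxy)-2-hydroxy-6-pentylbenzoyl]oxy}-2-hydroxy-6-pentylbenzoate
Product: 7 benzyl 3-(benzyloxy)-8-hydroxy-11-oxo-1,6-dipentyl-11H-dibenzo[b,e][1,4]dioxepine-7-carboxylate (the depsidone)
Conditions: graphite anode, Pt cathode, undivided cell, constant current (2 mA cm−2, 2.1 F mol−1), Bu4NPF6 (0.1 M), 2,6-lutidine (2 equiv), (CF3)2CHOH–CH2Cl2 (4:1), 5 mM, rt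
Reagents that add atoms: none
Why: Proposed new method: base-assisted anodic oxidation of the ring B salicylate phenol (loss of two electrons and one proton) should give a phenoxonium ion whose positive charge is largest at C5, para to the oxygen; the ring A C2 hydroxyl, held over that carbon by the planar ester tether, adds to it, loss of the C5 proton restores the aromatic ring, and the protons are reduced to H2 at the cathode. Because the C4 oxygen substituents of both rings are meta to the phenolic oxygens, the two phenols should oxidise at similar potentials, and if ring A is oxidised first its phenoxyl oxygen can combine with the same C5 position of an oxidised ring B, so both courses lead to 7. The closest known reactions are the oxidative cyclisation of depsides to depsidones with chemical oxidants such as MnO2 and the anodic formation of diaryl ethers from phenols; an electrochemical depside-to-depsidone closure is not established. The seven-membered dioxepinone ring closes by attack of oxygen on an sp2 carbon of ring B, formally 7-endo-trig when counted on the C4–C5 π bond, a geometry that the rigid aryl ester enforces. No stereocentre is formed. The step needs site selectivity for C5 over C3, both of which are ortho to the tethered C4 oxygen; this rests on the larger charge and spin density para to the phenoxyl oxygen and on the crowding of C3 between two oxygens. It also needs chemoselectivity against further oxidation of the para-aryloxy phenol product, which the hydrogen-bonding fluorinated solvent, high dilution and a charge limit near 2 F mol−1 are meant to secure.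

Step 6
Reactants: 7 benzyl 3-(benzyloxy)-8-hydroxy-11-oxo-1,6-dipentyl-11H-dibenzo[b,e][1,4]dioxepine-7-carboxylate
Product: 9 benzyl 5-[5-(benzyloxy)-2-(methoxycarbonyl)-3-pentylphenoxy]-2-hydroxy-4-methoxy-6-pentylbenzoate, via ring-opened diphenol diaryl ether 8 (not isolated)
Conditions: K2CO3 (3 equiv), MeOH–THF (1:1), 0 °C to rt; evaporate; then MeI (1.1 equiv), acetone, rt
Reagents that add atoms: methanol, CO; iodomethane, CI
Why: Methoxide generated from K2CO3 in methanol should cleave only the activated aryl ester of the lactone (transesterification), giving the ring A methyl ester and the ring B C4 phenoxide, while the ring B benzyl ester is a doubly ortho-substituted benzoate further deactivated by its phenoxide neighbours. The phenoxide set free, unlike the ester-chelated C2 hydroxyl, is then methylated by MeI (Williamson ether synthesis). Low temperature and acetone instead of a hot dipolar solvent are chosen so that a Smiles migration of ring A to the C4 oxygen does not compete.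

Step 7
Reactants: 9 benzyl 5-[5-(benzyloxy)-2-(methoxycarbonyl)-3-pentylphenoxy]-2-hydroxy-4-methoxy-6-pentylbenzoate
Product: 10 epiphorellic acid 1 (2-hydroxy-5-[5-hydroxy-2-(methoxycarbonyl)-3-pentylphenoxy]-4-methoxy-6-pentylbenzoic acid)
Conditions: H2 (1 atm), 10% Pd/C, EtOAc, rt
Reagents that add atoms: none
Why: Catalytic hydrogenolysis cleaves the benzyl ether and the benzyl ester in one neutral operation; the diaryl ether, the methyl ether and the methyl ester are not reduced, and the absence of acid protects the ring B acid from decarboxylation.

## Compound list

1 | olivetolic acid (2,4-dihydroxy-6-pentylbenzoic acid) | CCCCCc1cc(O)cc(O)c1C(=O)O | starting material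
2 | benzyl bromide | BrCc1ccccc1 | starting material
3 | benzyl 2,4-dihydroxy-6-pentylbenzoate | CCCCCc1cc(O)cc(O)c1C(=O)OCc1ccccc1 | intermediate
4 | benzyl 4-(benzyloxy)-2-hydroxy-6-pentylbenzoate | CCCCCc1cc(OCc2ccccc2)cc(O)c1C(=O)OCc1ccccc1 | intermediate
5 | 4-(benzyloxy)-2-hydroxy-6-pentylbenzoic acid | CCCCCc1cc(OCc2ccccc2)cc(O)c1C(=O)O | intermediate
6 | benzyl 4-{[4-(benzyloxy)-2-hydroxy-6-pentylbenzoyl]oxy}-2-hydroxy-6-pentylbenzoate | CCCCCc1cc(OCc2ccccc2)cc(O)c1C(=O)Oc1cc(O)c(C(=O)OCc2ccccc2)c(CCCCC)c1 | intermediate
7 | benzyl 3-(benzyloxy)-8-hydroxy-11-oxo-1,6-dipentyl-11H-dibenzo[b,e][1,4]dioxepine-7-carboxylate | CCCCCc1cc(OCc2ccccc2)cc2c1C(=O)Oc1cc(O)c(C(=O)OCc3ccccc3)c(CCCCC)c1O2 | intermediate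
8 | benzyl 5-[5-(benzyloxy)-2-(methoxycarbonyl)-3-pentylphenoxy]-2,4-dihydroxy-6-pentylbenzoate (formed as its potassium phenoxide) | CCCCCc1cc(OCc2ccccc2)cc(Oc2c(O)cc(O)c(C(=O)OCc3ccccc3)c2CCCCC)c1C(=O)OC | intermediate
9 | benzyl 5-[5-(benzyloxy)-2-(methoxycarbonyl)-3-pentylphenoxy]-2-hydroxy-4-methoxy-6-pentylbenzoate | CCCCCc1cc(OCc2ccccc2)cc(Oc2c(OC)cc(O)c(C(=O)OCc3ccccc3)c2CCCCC)c1C(=O)OC | intermediate
10 | epiphorellic acid 1 (2-hydroxy-5-[5-hydroxy-2-(methoxycarbonyl)-3-pentylphenoxy]-4-methoxy-6-pentylbenzoic acid) | CCCCCc1cc(O)cc(Oc2c(OC)cc(O)c(C(=O)O)c2CCCCC)c1C(=O)OC | target

## Step count and least certain steps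

Total step count: 7. Longest linear sequence: 7 steps (1 → 3 → 4 → 5 → 6 → 7 → 9 → 10; 3 enters a second time in step 4).

Step 5 (key step, carries the label "Proposed new method:"). What is most likely to go wrong:
- Oxidation centred on ring A followed by intermolecular coupling or solvent capture instead of ring closure.
- Closure at C3 instead of C5.
- Further oxidation of the product, whose ring B phenol now has a para aryloxy group and is easier to oxidise than the starting phenols; this would lead to quinoid material with loss of ring A.

A chemical oxidant such as MnO2 would change only the reagent. The fallback with known chemistry replaces C–H oxidation by a halogen-directed copper coupling within the same tether. It sets out from 3, which is brominated para to the C2 hydroxyl (NBS, CH2Cl2, −20 °C) to give benzyl 5-bromo-2,4-dihydroxy-6-pentylbenzoate F1, with removal of any 3-bromo isomer. Steglich esterification of F1 with 5 gives benzyl 4-{[4-(benzyloxy)-2-hydroxy-6-pentylbenzoyl]oxy}-5-bromo-2-hydroxy-6-pentylbenzoate F2. An intramolecular Ullmann diaryl ether synthesis (CuI, N,N-dimethylglycine, Cs2CO3, dioxane, 90 °C) then closes the seven-membered ring and comes back to the route at 7. The site of ether formation is then fixed by the bromine and no longer by the oxidation.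

Step 6. What is most likely to go wrong:
- Exchange of the benzyl ester of ring B for a methyl ester by methoxide, which could not be undone at the end.
- Migration of ring A from the C5 oxygen to the C4 oxygen through a spiro Meisenheimer intermediate (Smiles rearrangement) once the ortho phenoxide is free.
- Methylation of the chelated C2 hydroxyl.

The fallback avoids alkoxide altogether. It sets out from 7, whose lactone is opened hydrolytically (LiOH, THF–H2O, 0 °C, then mild acid) to 4-(benzyloxy)-2-{3-[(benzyloxy)carbonyl]-4,6-dihydroxy-2-pentylphenoxy}-6-pentylbenzoic acid F3. Treating F3 with MeI (2.2 equiv) and K2CO3 in acetone methylates the carboxylate and the C4 phenoxide together and comes back to the route at 9.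

Step 3. What is most likely to go wrong: incomplete hydrolysis of the doubly ortho-substituted ester under conditions mild enough for the substrate, or loss of CO2 from the electron-rich salicylic acid during acidification. The fallback uses an ester that is removed under neutral conditions. It sets out from 1, which is converted with allyl bromide and KHCO3 in DMF into allyl 2,4-dihydroxy-6-pentylbenzoate F4. Benzylation with 2 and K2CO3 gives allyl 4-(benzyloxy)-2-hydroxy-6-pentylbenzoate F5. Transfer of the allyl group to morpholine with catalytic Pd(PPh3)4 (zerovalent palladium, Tsuji–Trost deallylation, THF, rt) comes back to the route at 5.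

Step 4. What is most likely to go wrong: slow attack on the hindered activated acid, which allows rearrangement of the O-acylisourea to an unreactive N-acylurea, or self-condensation through the ortho hydroxyl of 5. The fallback masks acid and ortho hydroxyl together. It sets out from 5, which is condensed with acetone (trifluoroacetic anhydride, trifluoroacetic acid, 0 °C to rt) to 7-(benzyloxy)-2,2-dimethyl-5-pentyl-4H-1,3-benzodioxin-4-one F6. Irradiation of F6 (about 300 nm, CH2Cl2, rt) in the presence of 3 should release acetone and a quinoketene, which the free C4 hydroxyl of 3 captures; this comes back to the route at 6.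

## Further compounds

F1 | step 5 | benzyl 5-bromo-2,4-dihydroxy-6-pentylbenzoate | CCCCCc1c(Br)c(O)cc(O)c1C(=O)OCc1ccccc1
F2 | step 5 | benzyl 4-{[4-(benzyloxy)-2-hydroxy-6-pentylbenzoyl]oxy}-5-bromo-2-hydroxy-6-pentylbenzoate | CCCCCc1cc(OCc2ccccc2)cc(O)c1C(=O)Oc1cc(O)c(C(=O)OCc2ccccc2)c(CCCCC)c1Br
F3 | step 6 | 4-(benzyloxy)-2-{3-[(benzyloxy)carbonyl]-4,6-dihydroxy-2-pentylphenoxy}-6-pentylbenzoic acid | CCCCCc1cc(OCc2ccccc2)cc(Oc2c(O)cc(O)c(C(=O)OCc3ccccc3)c2CCCCC)c1C(=O)O
F4 | step 3 | allyl 2,4-dihydroxy-6-pentylbenzoate | CCCCCc1cc(O)cc(O)c1C(=O)OCC=C
F5 | step 3 | allyl 4-(benzyloxy)-2-hydroxy-6-pentylbenzoate | CCCCCc1cc(OCc2ccccc2)cc(O)c1C(=O)OCC=C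
F6 | step 4 | 7-(benzyloxy)-2,2-dimethyl-5-pentyl-4H-1,3-benzodioxin-4-one | CCCCCc1cc(OCc2ccccc2)cc2OC(C)(C)OC(=O)c12
A1 | alternative 1 | 5-(benzyloxy)-2-(trimethylsilyl)-1,3-phenylene bis(trifluoromethanesulfonate) | C[Si](C)(C)c1c(OS(=O)(=O)C(F)(F)F)cc(OCc2ccccc2)cc1OS(=O)(=O)C(F)(F)F
A2 | alternative 1 | benzyl 2-(benzyloxy)-5-hydroxy-4-methoxy-6-pentylbenzoate | CCCCCc1c(O)c(OC)cc(OCc2ccccc2)c1C(=O)OCc1ccccc1
A3 | alternative 1 | carbon dioxide | O=C=O
A4 | alternative 1 | 4-(benzyloxy)-2-{4-(benzyloxy)-3-[(benzyloxy)carbonyl]-6-methoxy-2-pentylphenoxy}-6-{[(trifluoromethyl)sulfonyl]oxy}benzoic acid | OC(=O)c1c(OS(=O)(=O)C(F)(F)F)cc(OCc2ccccc2)cc1Oc1c(OC)cc(OCc2ccccc2)c(C(=O)OCc2ccccc2)c1CCCCC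
A5 | alternative 2 | methyl 4-(benzyloxy)-2-{[2,4-dimethoxy-4-(trimethylsilyloxy)buta-1,3-dien-1-yl]oxy}-6-pentylbenzoate (double-bond geometry not defined) | CCCCCc1cc(OCc2ccccc2)cc(OC=C(OC)C=C(OC)O[Si](C)(C)C)c1C(=O)OC
A6 | alternative 2 | benzyl oct-2-ynoate | CCCCCC#CC(=O)OCc1ccccc1
A7 | alternative 2 | benzyl 5-[5-(benzyloxy)-2-(methoxycarbonyl)-3-pentylphenoxy]-2-hydroxy-4-methoxy-6-pentylbenzoate (identical with 9) | CCCCCc1cc(OCc2ccccc2)cc(Oc2c(OC)cc(O)c(C(=O)OCc3ccccc3)c2CCCCC)c1C(=O)OC
A8 | alternative 3 | methyl 4-(benzyloxy)-2-[(2-oxonon-3-en-3-yl)oxy]-6-pentylbenzoate (double-bond geometry not defined) | CCCCCC=C(Oc1cc(OCc2ccccc2)cc(CCCCC)c1C(=O)OC)C(C)=O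
A9 | alternative 3 | dibenzyl malonate | O=C(CC(=O)OCc1ccccc1)OCc1ccccc1
A10 | alternative 3 | benzyl rac-(1R,5S,6R)-5-[5-(benzyloxy)-2-(methoxycarbonyl)-3-pentylphenoxy]-2,4-dioxo-6-pentylcyclohexane-1-carboxylate (racemic, 1,6-trans and 5,6-trans; one enantiomer drawn) | CCCCC[C@@H]1[C@@H](C(=O)OCc2ccccc2)C(=O)CC(=O)[C@H]1Oc1cc(OCc2ccccc2)cc(CCCCC)c1C(=O)OC
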